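**Strategy.** The route rests on cutting the C6–C6′ biaryl bond that joins the two ring A units, one from the all-cis (4R) and one from the 3,4-trans (4S) flavan-3,4-diol. In each half C6 is the only C–H ortho to O7, because C8 carries oxygen. The two O7 phenols are therefore tied through a diisopropylsilylene bridge, with bromine at C6′ of the 4S half. One palladium-catalysed intramolecular C–H arylation then forms the biaryl bond and a temporary seven-membered dibenzodioxasilepine ring, pairing the two epimers without homodimers. All other hydroxyls are TBS ethers; fluoride finally removes bridge and ethers together.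

Key step: step 14

Remarks on the chemistry (TBS = tert-butyldimethylsilyl, MOM = methoxymethyl, TMS = trimethylsilyl, OTf = trifluoromethanesulfonate):
- Structure check: the first half of the target is (2R,3R,4R), 2,3-cis-3,4-cis; the second is (2R,3R,4S), 2,3-cis-3,4-trans. The bridged bromide 19 and its cyclised product 20 agree with this and need no correction. In every 3,4-bis-silyl ether C3 is formally S by the CIP rules (O–Si outranks O–C) although its geometry is unchanged.
- Assumption: the enantiomer of 7 that is carried on is assigned as (2R,3R,4R) by electronic circular dichroism and confirmed by anomalous-dispersion X-ray analysis of bromide 16.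
- Design choices: O7 is marked from the first step as a MOM ether on the most acidic hydroxyl of gallacetophenone and stays etherified through the ring hydrogenation. The all-cis triad comes from a Raney Ni hydrogenation followed by resolution. After O7 is unmasked, no step generates a phenoxide next to the 8-OTBS group, so the silyl group cannot shift to O7.

Step 1
Reactants: 1 gallacetophenone (1-(2,3,4-trihydroxyphenyl)ethan-1-one)
Product: 2 1-[2,3-dihydroxy-4-(methoxymethoxy)phenyl]ethan-1-one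
Conditions: MOMCl (1.0 equiv), K2CO3 (1.0 equiv), acetone, 0 °C to rt, N2
Reagents that add atoms: chloromethyl methyl ether, COCCl
Why: Williamson-type O-alkylation; the 4-OH para to the acetyl group is the most acidic phenol, the 2-OH is hydrogen-bonded to the carbonyl and the 3-OH is flanked on both sides, so one equivalent of MOMCl should alkylate O4 (the future O7).

Step 2
Reactants: 2 1-[2,3-dihydroxy-4-(methoxymethoxy)phenyl]ethan-1-one
Product: 3 1-[3-(benzyloxy)-2-hydroxy-4-(methoxymethoxy)phenyl]ethan-1-one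
Conditions: BnBr (1.1 equiv), K2CO3, DMF, rt
Reagents that add atoms: benzyl bromide, BrCc1ccccc1
Why: Williamson ether synthesis at the remaining non-chelated 3-OH (the future O8); the chelated 2-OH is not alkylated under carbonate conditions and is kept for closure of ring C.

Step 3
Reactants: 3 1-[3-(benzyloxy)-2-hydroxy-4-(methoxymethoxy)phenyl]ethan-1-one, 4 4-(benzyloxy)benzaldehyde
Product: 5 (E)-1-[3-(benzyloxy)-2-hydroxy-4-(methoxymethoxy)phenyl]-3-[4-(benzyloxy)phenyl]prop-2-en-1-one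
Conditions: KOH (50% aq.), EtOH–THF, rt; then AcOH to pH 6
Reagents that add atoms: none
Why: Claisen–Schmidt condensation; the aldehyde cannot enolise and E1cB dehydration of the aldol gives the conjugated E-enone, with MOM and benzyl ethers inert to hydroxide.

Step 4
Reactants: 5 (E)-1-[3-(benzyloxy)-2-hydroxy-4-(methoxymethoxy)phenyl]-3-[4-(benzyloxy)phenyl]prop-2-en-1-one
Product: 6 8-(benzyloxy)-2-[4-(benzyloxy)phenyl]-3-hydroxy-7-(methoxymethoxy)-4H-chromen-4-one
Conditions: H2O2 (30% aq.), NaOH (2 M aq.), MeOH–THF, 0 °C to rt; then AcOH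
Reagents that add atoms: hydrogen peroxide, OO
Why: Algar–Flynn–Oyamada reaction; hydroperoxide epoxidises the enone, the 2′-phenoxide closes ring C and the dihydroflavonol is oxidised on to the flavonol, which is the expected product for a chalcone without a 6′-substituent.

Step 5
Reactants: 6 8-(benzyloxy)-2-[4-(benzyloxy)phenyl]-3-hydroxy-7-(methoxymethoxy)-4H-chromen-4-one
Product: 7 rac-(2R,3R,4R)-2-(4-hydroxyphenyl)-7-(methoxymethoxy)chromane-3,4,8-triol (racemic 2,3-cis-3,4-cis diol)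
Conditions: H2 (60 bar), Raney Ni (W-2, washed neutral), EtOH–EtOAc, 70 °C
Reagents that add atoms: none
Why: Heterogeneous hydrogenation; syn delivery of hydrogen to C2=C3 and then to C4=O from the face away from the 2-aryl group should set the racemic all-cis triad, as in the classical Raney nickel reduction of flavonol ethers, while both benzyl ethers are hydrogenolysed and O7 stays etherified so that no para-quinone methide can form at C4.

Step 6
Reactants: 7 rac-(2R,3R,4R)-2-(4-hydroxyphenyl)-7-(methoxymethoxy)chromane-3,4,8-triol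
Product: 8 (2R,3R,4R)-2-(4-hydroxyphenyl)-7-(methoxymethoxy)chromane-3,4,8-triol
Conditions: preparative SFC, amylose tris(3,5-dimethylphenylcarbamate) phase, CO2–MeOH
Reagents that add atoms: none
Why: Resolution of a racemate by chromatography on a chiral stationary phase; no bond is made or broken, and the polar triol with two aryl groups should resolve well on a polysaccharide phase, which fixes the absolute configuration of C2, C3 and C4 for both halves.

Step 7
Reactants: 8 (2R,3R,4R)-2-(4-hydroxyphenyl)-7-(methoxymethoxy)chromane-3,4,8-triol (about half of the material)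
Product: 9 (2R,3R,4S)-2-(4-hydroxyphenyl)-7-(methoxymethoxy)chromane-3,4,8-triol (2,3-cis-3,4-trans)
Conditions: HCl (0.02 M aq.)–THF 1:1, 5 mM, 40 °C; NaHCO3; SiO2 separation, recovered 8 returned to step 7 or 8
Reagents that add atoms: water, O
Why: Acid-catalysed SN1 epimerisation at C4; the benzylic carbinol ionises to a cation stabilised by O1 and the para O7 ether, water returns mainly anti to the 3-OH to give the 3,4-trans epimer, C2 and C3 are not involved, and high dilution in a water-rich medium disfavours capture of the cation by a second flavan.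

Step 8
Reactants: 8 (2R,3R,4R)-2-(4-hydroxyphenyl)-7-(methoxymethoxy)chromane-3,4,8-triol
Product: 10 (2R,3S,4R)-7-(methoxymethoxy)-3,4,8-tris(TBS-oxy)-2-[4-(TBS-oxy)phenyl]chromane
Conditions: TBSOTf (6 equiv), 2,6-lutidine (9 equiv), CH2Cl2, −40 °C to rt
Reagents that add atoms: tert-butyldimethylsilyl trifluoromethanesulfonate, CC(C)(C)[Si](C)(C)OS(=O)(=O)C(F)(F)F
Why: Silyl ether formation with the triflate and 2,6-lutidine, reactive enough for the hindered 8-OH and the vicinal cis-diol; the MOM acetal should survive the buffered, cold conditions and no stereocentre is touched.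

Step 9
Reactants: 9 (2R,3R,4S)-2-(4-hydroxyphenyl)-7-(methoxymethoxy)chromane-3,4,8-triol
Product: 11 (2R,3S,4S)-7-(methoxymethoxy)-3,4,8-tris(TBS-oxy)-2-[4-(TBS-oxy)phenyl]chromane
Conditions: TBSOTf (6 equiv), 2,6-lutidine (9 equiv), CH2Cl2, −40 °C to rt
Reagents that add atoms: tert-butyldimethylsilyl trifluoromethanesulfonate, CC(C)(C)[Si](C)(C)OS(=O)(=O)C(F)(F)F
Why: Same silyl ether formation on the 4S epimer; protection of the C4 carbinol fixes the newly set configuration against later ionisation.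

Step 10
Reactants: 10 (2R,3S,4R)-7-(methoxymethoxy)-3,4,8-tris(TBS-oxy)-2-[4-(TBS-oxy)phenyl]chromane
Product: 13 (2R,3S,4R)-3,4,8-tris(TBS-oxy)-2-[4-(TBS-oxy)phenyl]chroman-7-ol, via 7-O-trimethylsilyl ether 12 (not isolated)
Conditions: TMSOTf (3 equiv), 2,2′-bipyridyl (4.5 equiv), CH2Cl2, 0 °C to rt; then H2O, rt; pH 7 buffer
Reagents that add atoms: none
Why: Chemoselective cleavage of an aryl MOM ether by silyl triflate and 2,2′-bipyridyl (aryl MOM ether to aryl TMS ether, then hydrolysis); the conditions are non-acidic, so TBS ethers and the benzylic C4 silyl ether should persist, and no base is present that could move the 8-O-silyl group to the freed O7.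

Step 11
Reactants: 11 (2R,3S,4S)-7-(methoxymethoxy)-3,4,8-tris(TBS-oxy)-2-[4-(TBS-oxy)phenyl]chromane
Product: 15 (2R,3S,4S)-3,4,8-tris(TBS-oxy)-2-[4-(TBS-oxy)phenyl]chroman-7-ol, via 7-O-trimethylsilyl ether 14 (not isolated)
Conditions: TMSOTf (3 equiv), 2,2′-bipyridyl (4.5 equiv), CH2Cl2, 0 °C to rt; then H2O, rt; pH 7 buffer
Reagents that add atoms: none
Why: Same aryl MOM ether cleavage by silyl triflate and 2,2′-bipyridyl on the 4S series, again without acid or base strong enough to disturb the C4 silyl ether or to trigger silyl migration.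

Step 12
Reactants: 15 (2R,3S,4S)-3,4,8-tris(TBS-oxy)-2-[4-(TBS-oxy)phenyl]chroman-7-ol
Product: 16 (2R,3S,4S)-6-bromo-3,4,8-tris(TBS-oxy)-2-[4-(TBS-oxy)phenyl]chroman-7-ol
Conditions: NBS (1.0 equiv), CH2Cl2, −40 to −20 °C, dark
Reagents that add atoms: N-bromosuccinimide, O=C1CCC(=O)N1Br
Why: Electrophilic aromatic bromination directed by the free 7-OH; C6 is its only open ortho position (C8 is oxygenated and the para carbon C4a is substituted) and the silylated ring B is much less activated, so monobromination at C6 is expected.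

Step 13
Reactants: 16 (2R,3S,4S)-6-bromo-3,4,8-tris(TBS-oxy)-2-[4-(TBS-oxy)phenyl]chroman-7-ol, 17 diisopropylsilyl bis(trifluoromethanesulfonate), 13 (2R,3S,4R)-3,4,8-tris(TBS-oxy)-2-[4-(TBS-oxy)phenyl]chroman-7-ol
Product: 19 {[(2R,3S,4R)-3,4,8-tris(TBS-oxy)-2-[4-(TBS-oxy)phenyl]chroman-7-yl]oxy}{[(2R,3S,4S)-6-bromo-3,4,8-tris(TBS-oxy)-2-[4-(TBS-oxy)phenyl]chroman-7-yl]oxy}di(propan-2-yl)silane, via aryloxysilyl triflate 18 (not isolated)
Conditions: 17 (1.05 equiv), 2,6-lutidine (4 equiv), CH2Cl2, −78 °C, slow addition of 16; then 13, −78 °C to rt; SiO2 deactivated with Et3N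
Reagents that add atoms: none
Why: Stepwise silyl ether formation at a silicon bis(triflate), the usual way to unsymmetrical silylene-linked ethers; the hindered bromophenol is added first so that substitution stops at the mono(aryloxy)silyl triflate, the second phenol then displaces the remaining triflate, the order of addition excludes homodimeric silanes, and 2,6-lutidine is too weak a base to form a phenoxide that could trigger O8-to-O7 silyl migration.

Step 14
Reactants: 19 O7,O7′-diisopropylsilylene-bridged pair of the 4R monomer (C6–H) and the 6′-bromo 4S monomer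
Product: 20 O7,O7′-diisopropylsilylene-bridged 6,6′-biflavan, octa-TBS (dibenzo[d,f][1,3,2]dioxasilepine)
Conditions: Pd(OAc)2 (10 mol %), PCy3·HBF4 (20 mol %), CsOPiv (caesium pivalate, 3 equiv), toluene (0.02 M), 4 Å MS, 110 °C, Ar
Reagents that add atoms: none
Why: Zerovalent palladium, formed from Pd(OAc)2 and PCy3, inserts into the C6′–Br bond of the 4S half, pivalate-assisted concerted metalation–deprotonation removes H6 of the 4R half, and reductive elimination from the eight-membered diarylpalladium (divalent) intermediate forms C6–C6′. The closest known reaction type is the intramolecular direct arylation of a bromophenol tethered to a second phenol as a bis(aryloxy)dialkylsilane, which gives silylene ethers of 2,2′-biphenols. The only ring formed is the seven-membered dibenzodioxasilepine, closed by C–C bond formation between the two carbons ortho to the O–Si–O linked oxygens as the palladacycle contracts on reductive elimination. No stereocentre is created: the new biaryl axis carries only two ortho oxygens beside two hydrogens and is not configurationally stable, and the six silylated carbinol centres are not touched. The step needs site selectivity for C6–H over C5–H and ring B, and cross- over homo-coupling; the bridge reaches only the carbon ortho to O7, which is C6 because C8 bears OTBS, and it holds exactly one 4R and one 4S unit at the metal. Dilute anhydrous conditions with a weakly nucleophilic carboxylate base are chosen to spare the Si–O bonds.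

Step 15
Reactants: 20 O7,O7′-diisopropylsilylene-bridged 6,6′-biflavan, octa-TBS
Product: 21 (2R,2′R,3R,3′R,4R,4′S)-2,2′-bis(4-hydroxyphenyl)-[6,6′-bichromane]-3,3′,4,4′,7,7′,8,8′-octol (target)
Conditions: HF·pyridine (excess), pyridine, THF, 0 °C to rt, polypropylene vessel; MeOSiMe3 quench; Sephadex LH-20 (MeOH) under Ar
Reagents that add atoms: none
Why: Fluoride-mediated global desilylation; buffered HF·pyridine should cleave the two aryloxy–silicon bonds of the bridge and all four aryl and four alkyl TBS ethers without ionising the C4 carbinols, and the non-aqueous quench keeps the air-sensitive polyphenol away from base.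

**Compound list**

1 | gallacetophenone | CC(=O)c1ccc(O)c(O)c1O | starting material
2 | 1-[2,3-dihydroxy-4-(methoxymethoxy)phenyl]ethan-1-one | CC(=O)c1ccc(OCOC)c(O)c1O | intermediate
3 | 1-[3-(benzyloxy)-2-hydroxy-4-(methoxymethoxy)phenyl]ethan-1-one | CC(=O)c1ccc(OCOC)c(OCc2ccccc2)c1O | intermediate
4 | 4-(benzyloxy)benzaldehyde | O=Cc1ccc(OCc2ccccc2)cc1 | starting material
5 | (E)-1-[3-(benzyloxy)-2-hydroxy-4-(methoxymethoxy)phenyl]-3-[4-(benzyloxy)phenyl]prop-2-en-1-one | COCOc1ccc(C(=O)/C=C/c2ccc(OCc3ccccc3)cc2)c(O)c1OCc1ccccc1 | intermediate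
6 | 8-(benzyloxy)-2-[4-(benzyloxy)phenyl]-3-hydroxy-7-(methoxymethoxy)-4H-chromen-4-one | COCOc1ccc2c(=O)c(O)c(-c3ccc(OCc4ccccc4)cc3)oc2c1OCc1ccccc1 | intermediate
7 | rac-(2R,3R,4R)-2-(4-hydroxyphenyl)-7-(methoxymethoxy)chromane-3,4,8-triol (both enantiomers, 2,3-cis-3,4-cis) | Oc1ccc([C@H]2Oc3c(ccc(OCOC)c3O)[C@@H](O)[C@H]2O)cc1.Oc1ccc([C@@H]2Oc3c(ccc(OCOC)c3O)[C@H](O)[C@@H]2O)cc1 | intermediate
8 | (2R,3R,4R)-2-(4-hydroxyphenyl)-7-(methoxymethoxy)chromane-3,4,8-triol | Oc1ccc([C@H]2Oc3c(ccc(OCOC)c3O)[C@@H](O)[C@H]2O)cc1 | intermediate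
9 | (2R,3R,4S)-2-(4-hydroxyphenyl)-7-(methoxymethoxy)chromane-3,4,8-triol | Oc1ccc([C@H]2Oc3c(ccc(OCOC)c3O)[C@H](O)[C@H]2O)cc1 | intermediate
10 | (2R,3S,4R)-7-(methoxymethoxy)-3,4,8-tris(TBS-oxy)-2-[4-(TBS-oxy)phenyl]chromane (2,3-cis-3,4-cis) | CC(C)(C)[Si](C)(C)Oc1ccc([C@H]2Oc3c(ccc(OCOC)c3O[Si](C)(C)C(C)(C)C)[C@@H](O[Si](C)(C)C(C)(C)C)[C@H]2O[Si](C)(C)C(C)(C)C)cc1 | intermediate
11 | (2R,3S,4S)-7-(methoxymethoxy)-3,4,8-tris(TBS-oxy)-2-[4-(TBS-oxy)phenyl]chromane (2,3-cis-3,4-trans) | CC(C)(C)[Si](C)(C)Oc1ccc([C@H]2Oc3c(ccc(OCOC)c3O[Si](C)(C)C(C)(C)C)[C@H](O[Si](C)(C)C(C)(C)C)[C@H]2O[Si](C)(C)C(C)(C)C)cc1 | intermediate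
12 | (2R,3S,4R)-3,4,8-tris(TBS-oxy)-2-[4-(TBS-oxy)phenyl]-7-(trimethylsilyloxy)chromane | CC(C)(C)[Si](C)(C)Oc1ccc([C@H]2Oc3c(ccc(O[Si](C)(C)C)c3O[Si](C)(C)C(C)(C)C)[C@@H](O[Si](C)(C)C(C)(C)C)[C@H]2O[Si](C)(C)C(C)(C)C)cc1 | intermediate
13 | (2R,3S,4R)-3,4,8-tris(TBS-oxy)-2-[4-(TBS-oxy)phenyl]chroman-7-ol | CC(C)(C)[Si](C)(C)Oc1ccc([C@H]2Oc3c(ccc(O)c3O[Si](C)(C)C(C)(C)C)[C@@H](O[Si](C)(C)C(C)(C)C)[C@H]2O[Si](C)(C)C(C)(C)C)cc1 | intermediate
14 | (2R,3S,4S)-3,4,8-tris(TBS-oxy)-2-[4-(TBS-oxy)phenyl]-7-(trimethylsilyloxy)chromane | CC(C)(C)[Si](C)(C)Oc1ccc([C@H]2Oc3c(ccc(O[Si](C)(C)C)c3O[Si](C)(C)C(C)(C)C)[C@H](O[Si](C)(C)C(C)(C)C)[C@H]2O[Si](C)(C)C(C)(C)C)cc1 | intermediate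
15 | (2R,3S,4S)-3,4,8-tris(TBS-oxy)-2-[4-(TBS-oxy)phenyl]chroman-7-ol | CC(C)(C)[Si](C)(C)Oc1ccc([C@H]2Oc3c(ccc(O)c3O[Si](C)(C)C(C)(C)C)[C@H](O[Si](C)(C)C(C)(C)C)[C@H]2O[Si](C)(C)C(C)(C)C)cc1 | intermediate
16 | (2R,3S,4S)-6-bromo-3,4,8-tris(TBS-oxy)-2-[4-(TBS-oxy)phenyl]chroman-7-ol | CC(C)(C)[Si](C)(C)Oc1ccc([C@H]2Oc3c(cc(Br)c(O)c3O[Si](C)(C)C(C)(C)C)[C@H](O[Si](C)(C)C(C)(C)C)[C@H]2O[Si](C)(C)C(C)(C)C)cc1 | intermediate
17 | diisopropylsilyl bis(trifluoromethanesulfonate) | CC(C)[Si](OS(=O)(=O)C(F)(F)F)(OS(=O)(=O)C(F)(F)F)C(C)C | starting material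
18 | {[(2R,3S,4S)-6-bromo-3,4,8-tris(TBS-oxy)-2-[4-(TBS-oxy)phenyl]chroman-7-yl]oxy}di(propan-2-yl)silyl trifluoromethanesulfonate | CC(C)(C)[Si](C)(C)Oc1ccc([C@H]2Oc3c(cc(Br)c(O[Si](C(C)C)(C(C)C)OS(=O)(=O)C(F)(F)F)c3O[Si](C)(C)C(C)(C)C)[C@H](O[Si](C)(C)C(C)(C)C)[C@H]2O[Si](C)(C)C(C)(C)C)cc1 | intermediate
19 | O7,O7′-diisopropylsilylene-bridged pair of 13 and 16 (4R half with C6–H, 4S half with C6′–Br) | CC(C)(C)[Si](C)(C)Oc1ccc([C@H]2Oc3c(ccc(O[Si](C(C)C)(C(C)C)Oc4c(Br)cc5c(c4O[Si](C)(C)C(C)(C)C)O[C@H](c4ccc(O[Si](C)(C)C(C)(C)C)cc4)[C@H](O[Si](C)(C)C(C)(C)C)[C@H]5O[Si](C)(C)C(C)(C)C)c3O[Si](C)(C)C(C)(C)C)[C@@H](O[Si](C)(C)C(C)(C)C)[C@H]2O[Si](C)(C)C(C)(C)C)cc1 | intermediate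
20 | O7,O7′-diisopropylsilylene-bridged 6,6′-biflavan, octa-TBS | CC(C)(C)[Si](C)(C)Oc1ccc([C@H]2Oc3c(cc4c(O[Si](C(C)C)(C(C)C)Oc5c-4cc6c(c5O[Si](C)(C)C(C)(C)C)O[C@H](c7ccc(O[Si](C)(C)C(C)(C)C)cc7)[C@H](O[Si](C)(C)C(C)(C)C)[C@H]6O[Si](C)(C)C(C)(C)C)c3O[Si](C)(C)C(C)(C)C)[C@@H](O[Si](C)(C)C(C)(C)C)[C@H]2O[Si](C)(C)C(C)(C)C)cc1 | intermediate
21 | (2R,2′R,3R,3′R,4R,4′S)-2,2′-bis(4-hydroxyphenyl)-[6,6′-bichromane]-3,3′,4,4′,7,7′,8,8′-octol | Oc1ccc([C@H]2Oc3c(cc(-c4cc5c(c(O)c4O)O[C@H](c4ccc(O)cc4)[C@H](O)[C@H]5O)c(O)c3O)[C@@H](O)[C@H]2O)cc1 | target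

**Step count.** Total: 15 steps. Longest linear sequence: 13 steps (steps 1–7, 9, 11, 12, 13, 14, 15).

**Steps most likely to fail**

Step 14. What may go wrong: hydrodebromination of the aryl–palladium intermediate, slow C–H metalation at the crowded electron-rich C6, or carboxylate-induced opening of the Si–O bridge before cyclisation. The fallback sets out from 13 (with 16 and 17) and comes back at 20; it replaces C–H activation by coupling of two carbon–halogen bonds. Phenol 13 is brominated with NBS as in step 12 to give (2R,3S,4R)-6-bromo-3,4,8-tris(TBS-oxy)-2-[4-(TBS-oxy)phenyl]chroman-7-ol F1. F1 and 16 are joined through 17 under the conditions of step 13 to the silylene-bridged 6,6′-dibromide F2. F2 is then closed by an intramolecular reductive Ullmann-type coupling mediated by zerovalent nickel (Ni(cod)2, 2,2′-bipyridyl, DMF–toluene, 60 °C), which should deliver 20.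

Step 5. What may go wrong: hydrogenolysis of the benzylic C4–O or C2–O1 bonds, or epimerisation at C2, once the 4′- and 8-phenols are unmasked at the temperature needed to saturate the pyranone; debenzylation may also be incomplete. The fallback sets out from 6 and comes back at 7; it separates debenzylation from ring reduction so that no free phenol is present during the latter. The benzyl ethers are removed first under mild conditions that leave the pyranone intact (H2 1 bar, Pd/C, EtOAc–MeOH, rt), giving 3,8-dihydroxy-2-(4-hydroxyphenyl)-7-(methoxymethoxy)-4H-chromen-4-one F3. Acetylation (Ac2O, pyridine) gives the triacetate F4. Raney Ni hydrogenation in EtOAc then gives the racemic all-cis 4-hydroxy triacetate F5, and methanolysis (K2CO3, MeOH, 0 °C, Ar) returns 7.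

Step 7. What may go wrong: capture of the C4 cation by a second flavan ring (self-condensation), ionisation too slow at an acidity the MOM acetal tolerates, or partial hydrolysis of the acetal. The fallback sets out from 8 and comes back at 9; it inverts C4 by SN2 displacement and avoids a free cation. The two phenols of 8 are silylated selectively (TBSCl 2.1 equiv, imidazole, DMF, 0 °C) to give (2R,3R,4R)-8-(TBS-oxy)-2-[4-(TBS-oxy)phenyl]-7-(methoxymethoxy)chromane-3,4-diol F6. A Mitsunobu reaction (4-nitrobenzoic acid, PPh3, DIAD, toluene, 0 °C) should esterify the more reactive benzylic C4 carbinol with inversion, since the cis-3-OH cannot close an epoxide, giving the 3,4-trans 4-(4-nitrobenzoate) F7. K2CO3 in MeOH then removes the ester and both aryl silyl ethers to give 9.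

**Further compounds**

F1 | step 14 | (2R,3S,4R)-6-bromo-3,4,8-tris(TBS-oxy)-2-[4-(TBS-oxy)phenyl]chroman-7-ol | CC(C)(C)[Si](C)(C)Oc1ccc([C@H]2Oc3c(cc(Br)c(O)c3O[Si](C)(C)C(C)(C)C)[C@@H](O[Si](C)(C)C(C)(C)C)[C@H]2O[Si](C)(C)C(C)(C)C)cc1
F2 | step 14 | O7,O7′-diisopropylsilylene-bridged pair of F1 and 16 (6,6′-dibromide) | CC(C)(C)[Si](C)(C)Oc1ccc([C@H]2Oc3c(cc(Br)c(O[Si](C(C)C)(C(C)C)Oc4c(Br)cc5c(c4O[Si](C)(C)C(C)(C)C)O[C@H](c4ccc(O[Si](C)(C)C(C)(C)C)cc4)[C@H](O[Si](C)(C)C(C)(C)C)[C@H]5O[Si](C)(C)C(C)(C)C)c3O[Si](C)(C)C(C)(C)C)[C@@H](O[Si](C)(C)C(C)(C)C)[C@H]2O[Si](C)(C)C(C)(C)C)cc1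
F3 | step 5 | 3,8-dihydroxy-2-(4-hydroxyphenyl)-7-(methoxymethoxy)-4H-chromen-4-one | COCOc1ccc2c(=O)c(O)c(-c3ccc(O)cc3)oc2c1O
F4 | step 5 | 2-(4-acetoxyphenyl)-7-(methoxymethoxy)-4-oxo-4H-chromene-3,8-diyl diacetate | COCOc1ccc2c(=O)c(OC(C)=O)c(-c3ccc(OC(C)=O)cc3)oc2c1OC(C)=O
F5 | step 5 | rac-(2R,3R,4R)-2-(4-acetoxyphenyl)-4-hydroxy-7-(methoxymethoxy)chromane-3,8-diyl diacetate (both enantiomers, all-cis) | CC(=O)Oc1ccc([C@H]2Oc3c(ccc(OCOC)c3OC(C)=O)[C@@H](O)[C@H]2OC(C)=O)cc1.CC(=O)Oc1ccc([C@@H]2Oc3c(ccc(OCOC)c3OC(C)=O)[C@H](O)[C@@H]2OC(C)=O)cc1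
F6 | step 7 | (2R,3R,4R)-8-(TBS-oxy)-2-[4-(TBS-oxy)phenyl]-7-(methoxymethoxy)chromane-3,4-diol | CC(C)(C)[Si](C)(C)Oc1ccc([C@H]2Oc3c(ccc(OCOC)c3O[Si](C)(C)C(C)(C)C)[C@@H](O)[C@H]2O)cc1
F7 | step 7 | (2R,3S,4S)-8-(TBS-oxy)-2-[4-(TBS-oxy)phenyl]-3-hydroxy-7-(methoxymethoxy)chroman-4-yl 4-nitrobenzoate (2,3-cis-3,4-trans) | CC(C)(C)[Si](C)(C)Oc1ccc([C@H]2Oc3c(ccc(OCOC)c3O[Si](C)(C)C(C)(C)C)[C@H](OC(=O)c3ccc(cc3)[N+](=O)[O-])[C@H]2O)cc1
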